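A trap in this flask is to treat the top of the target curve as a matter of rate constants, when the step that makes target runs both ways. The reagent, charged at 0.190 M, less than the 0.20 M of starting material, is the limiting reagent, so you can reckon the top from balances.

| flask | starting material | reagent | second substrate | protic impurity | catalyst | remark | time |
|---|---|---|---|---|---|---|---|
| noon | 0.28 M | 0.19 M | 0.20 M | 0.010 M | 30 mM | run made earlier |  |
| spring | 0.44 M | 0.19 M | 0.20 M | 0.010 M | 30 mM | run made earlier |  |
| flask | 0.20 M | 0.190 M | 0.200 M | 0.0100 M | 30 mM |  | 4.0 min |

- noon (time / min: target / %): 0.250: 32; 0.667: 46; 1.50: 42; 4.00: 40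
- spring (time / min: target / %): 0.250: 28; 0.667: 34; 1.50: 34; 4.00: 32

(each reading ± 1.5 percentage points)

- what may be going on: starting material + reagent + catalyst <-> catalyst + target; second substrate + reagent + catalyst -> catalyst + second product; starting material + protic impurity -> quenched substrate

- the moment within 4.0 min at which there is most target
- the amount of target, in percent of the starting material charged, at that time

Assume that the protic impurity takes its own charge of starting material, and that the quotient of the reversible step holds steady at the top of each run:

c(starting material) = charge − c(protic impurity charged) − c(target)
c(reagent) = charge − c(target) − c(second product)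
quotient = c(target) / [c(starting material) · c(reagent)]

Leaving out second product, the readings at 0.667 min give 14.9 M⁻¹ for noon and 13.2 M⁻¹ for spring. Their mean, 14.1 M⁻¹, puts target in the flask at 0.104 M, or 52.0%.

But the second substrate also draws reagent. I price that leak from the noon target readings, which sink from 46% to 40%, and with their scatter that gives a rough 0.00504 M min⁻¹. With the leak in the balance, the mean becomes 15.1 M⁻¹, the standing quotient, a reading of the field's reaction quotient.

Is the flask's top as early as those runs' tops? The flask has less starting material than either run, so I place its top between 0.667 min and 1.50 min, at 1.00 min. That costs 0.00504 M of reagent and gives 0.104 M, or 52.0%, to set beside the earlier 52.0%.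

The forecast gives more target than my reckoning, and later than my time: 57% at 1.4 min, “with a broad maximum”.

The flask gives 48.3% at 0.962 min.

    starting material + reagent + catalyst ⇌ catalyst + target (K = 13.0 M⁻¹, k = 10.0 M⁻² s⁻¹)
    second substrate + reagent + catalyst → catalyst + second product (k = 0.410 M⁻² s⁻¹)
    starting material + protic impurity → quenched substrate (k = 3.10 M⁻¹ s⁻¹)

That is less than my reckoning of 52.0%. Second product in the flask stands at 0.0139 M at that time, more than the 0.00504 M I allowed. With that amount in the balance, 15.1 M⁻¹ gives 0.101 M, or 50.5%. In the neighbour charged with 0.11 M of reagent, my allowed leak and 15.1 M⁻¹ give 0.0680 M, or 34.0%; its computed best is 31.8%.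

Readings and results come from a simulation with made-up constants.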